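**Retrosynthetic overview**

- Feature: ring A is a 1,2,3,4-tetrasubstituted benzene. C1 carries the propenoate carbon C7 and C2 the diarylacrylate carbon Cα, directly beside the C3 oxygen (C4 also oxygenated). This is the pattern left when a 3,4-dioxygenated aryne C1≡C2 takes a carbon nucleophile at C1 and an electrophile at C2.
- Last disconnections: acid removal of four catechol acetonides and two tert-butyl esters; before that, cross-metathesis at C7=C8 between a C1 vinyl group and the acrylate of protected (R)-danshensu.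
- Key disconnection: bonds C1–C7 and C2–Cα in one pot. An aryne from an ortho-iodoaryl sulfonate takes vinylmagnesium bromide, and the resulting C2 organometal, after transfer to zinc, is coupled under palladium with a (Z)-α-bromocinnamate that already carries the first danshensu ester.
- Fragments: the aryne precursor and the bromocinnamic acid both come from protocatechualdehyde acetonide (Baeyer–Villiger oxidation and carbamate-directed iodination; bromo-Wittig olefination). The alcohol and the acrylate come from (R)-danshensu, which supplies both stereocentres.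
- Ring order: no ring of the target skeleton is formed; the four arenes are bought, and only acetonide rings are put on and removed.

Key step: step 14

Assumption: danshensu is used as the free (R)-acid (a sodium salt is acidified and extracted first). Ring A positions C1, C2, C3, C4 correspond to C5, C4, C3a, C7a of the 2,2-dimethyl-1,3-benzodioxole numbering.

**Route**

Step 1
Reactants: 1 3,4-dihydroxybenzaldehyde (protocatechualdehyde)
Product: 2 2,2-dimethyl-1,3-benzodioxole-5-carbaldehyde
Conditions: Me2C(OMe)2, TsOH·H2O (cat.), benzene, reflux, Soxhlet (4 Å MS); aqueous work-up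
Reagents that add atoms: 2,2-dimethoxypropane, COC(C)(C)OC
Why: Acid-catalysed transketalisation of the catechol, driven by removal of methanol, should give the aryl acetonide; any aldehyde dimethyl acetal is hydrolysed at work-up.

Step 2
Reactants: 2 2,2-dimethyl-1,3-benzodioxole-5-carbaldehyde
Product: 4 2,2-dimethyl-1,3-benzodioxol-5-ol, via aryl formate 3 (not isolated)
Conditions: mCPBA, CH2Cl2, 0 °C → rt; aq NaHCO3 wash; then K2CO3 (cat.), MeOH, rt
Reagents that add atoms: 3-chloroperoxybenzoic acid (mCPBA), O=C(OO)c1cccc(Cl)c1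
Why: In this Baeyer–Villiger (Dakin-type) oxidation the electron-rich aryl group migrates to give the aryl formate, which base-catalysed methanolysis cleaves to the phenol.

Step 3
Reactants: 4 2,2-dimethyl-1,3-benzodioxol-5-ol
Product: 5 2,2-dimethyl-1,3-benzodioxol-5-yl N,N-diethylcarbamate
Conditions: NaH, THF, 0 °C; Et2NCOCl, 0 °C → rt
Reagents that add atoms: N,N-diethylcarbamoyl chloride, CCN(CC)C(=O)Cl
Why: O-Carbamoylation of the sodium phenoxide installs a strong directing group for ortho-metalation.

Step 4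
Reactants: 5 2,2-dimethyl-1,3-benzodioxol-5-yl N,N-diethylcarbamate
Product: 7 4-iodo-2,2-dimethyl-1,3-benzodioxol-5-yl N,N-diethylcarbamate, via aryllithium 6 (not isolated)
Conditions: s-BuLi, TMEDA, THF, −78 °C; I2, −78 °C → rt
Reagents that add atoms: iodine, II
Why: In this directed ortho-metalation the C4–H lies between the carbamate and the dioxole oxygen, so both groups direct lithiation there, and quenching with iodine at −78 °C precedes any anionic Fries rearrangement.

Step 5
Reactants: 7 4-iodo-2,2-dimethyl-1,3-benzodioxol-5-yl N,N-diethylcarbamate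
Product: 8 4-iodo-2,2-dimethyl-1,3-benzodioxol-5-ol
Conditions: NaOH, EtOH/H2O, reflux; then aq NH4Cl
Reagents that add atoms: none
Why: Basic hydrolysis of the aryl carbamate frees the phenol, while the aryl ketal and the aryl iodide are inert to hydroxide.

Step 6
Reactants: 8 4-iodo-2,2-dimethyl-1,3-benzodioxol-5-ol
Product: 9 4-iodo-2,2-dimethyl-1,3-benzodioxol-5-yl 4-chlorobenzenesulfonate
Conditions: 4-ClC6H4SO2Cl, Et3N, DMAP (cat.), CH2Cl2, 0 °C → rt
Reagents that add atoms: 4-chlorobenzenesulfonyl chloride, O=S(=O)(Cl)c1ccc(Cl)cc1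
Why: O-Sulfonylation of the phenol gives the ortho-iodoaryl sulfonate, an established aryne precursor.

Step 7
Reactants: 2 2,2-dimethyl-1,3-benzodioxole-5-carbaldehyde
Product: 10 ethyl (Z)-2-bromo-3-(2,2-dimethyl-1,3-benzodioxol-5-yl)acrylate
Conditions: Ph3P=C(Br)CO2Et, toluene, 60 °C
Reagents that add atoms: ethyl bromo(triphenylphosphoranylidene)acetate, CCOC(=O)C(Br)=P(c1ccccc1)(c1ccccc1)c1ccccc1
Why: Wittig olefination with the stabilised bromo ylide should favour the (Z)-α-bromoacrylate, in which the aryl group is trans to the ester.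

Step 8
Reactants: 10 ethyl (Z)-2-bromo-3-(2,2-dimethyl-1,3-benzodioxol-5-yl)acrylate
Product: 11 (Z)-2-bromo-3-(2,2-dimethyl-1,3-benzodioxol-5-yl)acrylic acid
Conditions: LiOH·H2O, THF/H2O, 0 °C → rt; then 1 M HCl, 0 °C
Reagents that add atoms: lithium hydroxide, [Li+].[OH-]
Why: Saponification at low temperature should cleave the ethyl ester without dehydrobromination to the arylpropiolate.

Step 9
Reactants: 12 (R)-3-(3,4-dihydroxyphenyl)lactic acid (danshensu)
Product: 13 (R)-5-[(2,2-dimethyl-1,3-benzodioxol-5-yl)methyl]-2,2-dimethyl-1,3-dioxolan-4-one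
Conditions: Me2C(OMe)2, TsOH·H2O (cat.), acetone/benzene, reflux, Soxhlet (4 Å MS)
Reagents that add atoms: 2,2-dimethoxypropane, COC(C)(C)OC
Why: Acid-catalysed ketalisation converts the α-hydroxy acid into the dioxolanone and the catechol into the acetonide in one operation, and no bond to the stereocentre is broken.

Step 10
Reactants: 13 (R)-5-[(2,2-dimethyl-1,3-benzodioxol-5-yl)methyl]-2,2-dimethyl-1,3-dioxolan-4-one
Product: 14 (R)-3-(2,2-dimethyl-1,3-benzodioxol-5-yl)-2-hydroxypropanoic acid
Conditions: LiOH·H2O, THF/H2O, 0 °C; then 1 M HCl to pH 3, 0 °C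
Reagents that add atoms: lithium hydroxide, [Li+].[OH-]
Why: The dioxolanone is an activated acyl ketal that hydroxide opens at 0 °C with loss of acetone, while the catechol acetonide is inert to base and the carbinol centre is untouched; any methyl ester formed in step 9 would converge on the same acid.

Step 11
Reactants: 14 (R)-3-(2,2-dimethyl-1,3-benzodioxol-5-yl)-2-hydroxypropanoic acid
Product: 15 tert-butyl (R)-3-(2,2-dimethyl-1,3-benzodioxol-5-yl)-2-hydroxypropanoate
Conditions: t-BuOC(=N-i-Pr)NH-i-Pr, CH2Cl2, rt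
Reagents that add atoms: O-tert-butyl-N,N′-diisopropylisourea, CC(C)N=C(OC(C)(C)C)NC(C)C
Why: In this isourea esterification the carboxylic acid protonates the isourea and is tert-butylated as its carboxylate, whereas the secondary alcohol does not react without a catalyst.

Step 12
Reactants: 11 (Z)-2-bromo-3-(2,2-dimethyl-1,3-benzodioxol-5-yl)acrylic acid; 15 tert-butyl (R)-3-(2,2-dimethyl-1,3-benzodioxol-5-yl)-2-hydroxypropanoate
Product: 16 tert-butyl (R)-2-{[(Z)-2-bromo-3-(2,2-dimethyl-1,3-benzodioxol-5-yl)acryloyl]oxy}-3-(2,2-dimethyl-1,3-benzodioxol-5-yl)propanoate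
Conditions: DCC, DMAP (cat.), CH2Cl2, 0 °C → rt
Reagents that add atoms: none
Why: Steglich esterification activates the acid, which has no α-hydrogen, and leaves the C–O bond of the alcohol intact, so the (R) centre is retained.

Step 13
Reactants: 15 tert-butyl (R)-3-(2,2-dimethyl-1,3-benzodioxol-5-yl)-2-hydroxypropanoate
Product: 17 tert-butyl (R)-2-(acryloyloxy)-3-(2,2-dimethyl-1,3-benzodioxol-5-yl)propanoate
Conditions: CH2=CHCOCl, Et3N, CH2Cl2, −20 → 0 °C
Reagents that add atoms: acryloyl chloride, C=CC(=O)Cl
Why: O-Acylation of the secondary alcohol with the acid chloride at low temperature gives the acrylate with the stereocentre untouched.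

Step 14
Reactants: 9 4-iodo-2,2-dimethyl-1,3-benzodioxol-5-yl 4-chlorobenzenesulfonate; 18 vinylmagnesium bromide; 16 tert-butyl (R)-2-{[(Z)-2-bromo-3-(2,2-dimethyl-1,3-benzodioxol-5-yl)acryloyl]oxy}-3-(2,2-dimethyl-1,3-benzodioxol-5-yl)propanoate
Product: 23 tert-butyl (R)-3-(2,2-dimethyl-1,3-benzodioxol-5-yl)-2-{[(E)-3-(2,2-dimethyl-1,3-benzodioxol-5-yl)-2-(2,2-dimethyl-5-vinyl-1,3-benzodioxol-4-yl)acryloyl]oxy}propanoate, via arylmagnesium chloride 19 (not isolated), via aryne 20 (not isolated), via vinylated arylmagnesium bromide 21 (not isolated), via arylzinc chloride 22 (not isolated)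
Conditions: 9 (1.5 equiv), i-PrMgCl·LiCl (1.55 equiv), THF, −78 °C; 18 (1.8 equiv), −78 °C → rt; ZnCl2 (2.0 equiv), 0 °C → rt; then 16 (1.0 equiv), Pd(OAc)2 (5 mol %), SPhos (10 mol %), 25–40 °C
Reagents that add atoms: none
Why: Iodine–magnesium exchange gives arylmagnesium 19, which on warming expels 4-chlorobenzenesulfonate to form aryne 20; vinylmagnesium bromide 18 adds across the C1≡C2 bond to give arylmagnesium 21, ZnCl2 converts it into arylzinc 22, and zerovalent palladium formed from Pd(OAc)2 and SPhos inserts into the C–Br bond of 16, transmetalates with 22 and reductively eliminates to 23. The closest known reaction types are the three-component coupling of 3-alkoxyarynes with Grignard reagents and electrophiles and the Negishi coupling of α-bromoacrylates with ortho-substituted arylzinc halides. No ring is closed and no stereocentre is formed, and the (R) centre of 16 is not touched because the organozinc is too weakly basic to enolise the ester. Regioselectivity comes from the C3 oxygen, whose inductive pull distorts the aryne so that the nucleophile enters at the remote carbon C1 and the metal ends at C2, beside that oxygen. Alkene geometry comes from oxidative addition and reductive elimination with retention at the (Z)-bromide, so that ring A ends cis to ring B in the (E)-diarylacrylate, which should also be the more stable isomer. Vinyl transfer to 16 is limited by keeping 18 close to one equivalent per aryne, moving all magnesium species to zinc before 16 is added, and using 16 as the limiting component.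

Step 15
Reactants: 23 the ring A styrene from step 14; 17 tert-butyl (R)-2-(acryloyloxy)-3-(2,2-dimethyl-1,3-benzodioxol-5-yl)propanoate
Product: 24 tetra-acetonide di-tert-butyl ester of salvianolic acid E (the (E)-propenoate at C1 esterified with protected (R)-danshensu, the (E)-diarylacrylate at C2 unchanged)
Conditions: 17 (3 equiv), second-generation Hoveyda–Grubbs catalyst RuCl2(H2IMes)(=CH-C6H4-2-O-i-Pr) (5–10 mol %), CH2Cl2, 40 °C
Reagents that add atoms: none
Why: Olefin cross-metathesis of a styrene with excess acrylate should give the (E)-enoate with loss of ethene; the trisubstituted, electron-poor diarylacrylate double bond does not engage the ruthenium carbene, and ring closure is impossible because it would form a four-membered ring.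

Step 16
Reactants: 24 tetra-acetonide di-tert-butyl ester of salvianolic acid E
Product: 25 salvianolic acid E
Conditions: TFA/H2O (9:1), argon, 0 °C → rt; reversed-phase chromatography
Reagents that add atoms: none
Why: Acid-catalysed hydrolysis of the four aryl ketals (a known cleavage of catechol acetonides in aqueous TFA) and acidolysis of the two tert-butyl esters proceed together, while the two ester links, both alkene geometries and both (R) centres should be untouched by acid at room temperature.

**Compound list**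

1 | 3,4-dihydroxybenzaldehyde | O=Cc1ccc(O)c(O)c1 | starting material
2 | 2,2-dimethyl-1,3-benzodioxole-5-carbaldehyde | O=Cc1ccc2OC(C)(C)Oc2c1 | intermediate
3 | 2,2-dimethyl-1,3-benzodioxol-5-yl formate | O=COc1ccc2OC(C)(C)Oc2c1 | intermediate
4 | 2,2-dimethyl-1,3-benzodioxol-5-ol | Oc1ccc2OC(C)(C)Oc2c1 | intermediate
5 | 2,2-dimethyl-1,3-benzodioxol-5-yl N,N-diethylcarbamate | CCN(CC)C(=O)Oc1ccc2OC(C)(C)Oc2c1 | intermediate
6 | 5-(diethylcarbamoyloxy)-2,2-dimethyl-1,3-benzodioxol-4-yllithium | CCN(CC)C(=O)Oc1ccc2OC(C)(C)Oc2c1[Li] | intermediate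
7 | 4-iodo-2,2-dimethyl-1,3-benzodioxol-5-yl N,N-diethylcarbamate | CCN(CC)C(=O)Oc1ccc2OC(C)(C)Oc2c1I | intermediate
8 | 4-iodo-2,2-dimethyl-1,3-benzodioxol-5-ol | Oc1ccc2OC(C)(C)Oc2c1I | intermediate
9 | 4-iodo-2,2-dimethyl-1,3-benzodioxol-5-yl 4-chlorobenzenesulfonate | CC1(C)Oc2ccc(OS(=O)(=O)c3ccc(Cl)cc3)c(I)c2O1 | intermediate
10 | ethyl (Z)-2-bromo-3-(2,2-dimethyl-1,3-benzodioxol-5-yl)acrylate | Br/C(=C\c1ccc2OC(C)(C)Oc2c1)C(=O)OCC | intermediate
11 | (Z)-2-bromo-3-(2,2-dimethyl-1,3-benzodioxol-5-yl)acrylic acid | Br/C(=C\c1ccc2OC(C)(C)Oc2c1)C(=O)O | intermediate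
12 | (R)-3-(3,4-dihydroxyphenyl)lactic acid (danshensu) | O[C@H](Cc1ccc(O)c(O)c1)C(=O)O | starting material
13 | (R)-5-[(2,2-dimethyl-1,3-benzodioxol-5-yl)methyl]-2,2-dimethyl-1,3-dioxolan-4-one | CC1(C)O[C@H](Cc2ccc3OC(C)(C)Oc3c2)C(=O)O1 | intermediate
14 | (R)-3-(2,2-dimethyl-1,3-benzodioxol-5-yl)-2-hydroxypropanoic acid | O[C@H](Cc1ccc2OC(C)(C)Oc2c1)C(=O)O | intermediate
15 | tert-butyl (R)-3-(2,2-dimethyl-1,3-benzodioxol-5-yl)-2-hydroxypropanoate | O[C@H](Cc1ccc2OC(C)(C)Oc2c1)C(=O)OC(C)(C)C | intermediate
16 | tert-butyl (R)-2-{[(Z)-2-bromo-3-(2,2-dimethyl-1,3-benzodioxol-5-yl)acryloyl]oxy}-3-(2,2-dimethyl-1,3-benzodioxol-5-yl)propanoate | Br/C(=C\c1ccc2OC(C)(C)Oc2c1)C(=O)O[C@H](Cc1ccc2OC(C)(C)Oc2c1)C(=O)OC(C)(C)C | intermediate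
17 | tert-butyl (R)-2-(acryloyloxy)-3-(2,2-dimethyl-1,3-benzodioxol-5-yl)propanoate | C=CC(=O)O[C@H](Cc1ccc2OC(C)(C)Oc2c1)C(=O)OC(C)(C)C | intermediate
18 | vinylmagnesium bromide | C=C[Mg]Br | starting material
19 | 5-(4-chlorobenzenesulfonyloxy)-2,2-dimethyl-1,3-benzodioxol-4-ylmagnesium chloride | CC1(C)Oc2ccc(OS(=O)(=O)c3ccc(Cl)cc3)c([Mg]Cl)c2O1 | intermediate
20 | 2,2-dimethyl-4,5-didehydro-1,3-benzodioxole (aryne) | CC1(C)OC2=C(O1)C#CC=C2 | intermediate
21 | 2,2-dimethyl-5-vinyl-1,3-benzodioxol-4-ylmagnesium bromide | C=Cc1ccc2OC(C)(C)Oc2c1[Mg]Br | intermediate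
22 | 2,2-dimethyl-5-vinyl-1,3-benzodioxol-4-ylzinc chloride | C=Cc1ccc2OC(C)(C)Oc2c1[Zn]Cl | intermediate
23 | tert-butyl (R)-3-(2,2-dimethyl-1,3-benzodioxol-5-yl)-2-{[(E)-3-(2,2-dimethyl-1,3-benzodioxol-5-yl)-2-(2,2-dimethyl-5-vinyl-1,3-benzodioxol-4-yl)acryloyl]oxy}propanoate | C=Cc1ccc2OC(C)(C)Oc2c1/C(=C\c1ccc2OC(C)(C)Oc2c1)C(=O)O[C@H](Cc1ccc2OC(C)(C)Oc2c1)C(=O)OC(C)(C)C | intermediate
24 | tetra-acetonide di-tert-butyl ester of salvianolic acid E | O=C(/C=C/c1ccc2OC(C)(C)Oc2c1/C(=C\c1ccc2OC(C)(C)Oc2c1)C(=O)O[C@H](Cc1ccc2OC(C)(C)Oc2c1)C(=O)OC(C)(C)C)O[C@H](Cc1ccc2OC(C)(C)Oc2c1)C(=O)OC(C)(C)C | intermediate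
25 | salvianolic acid E | O=C(/C=C/c1ccc(O)c(O)c1/C(=C\c1ccc(O)c(O)c1)C(=O)O[C@H](Cc1ccc(O)c(O)c1)C(=O)O)O[C@H](Cc1ccc(O)c(O)c1)C(=O)O | target

**Totals**

Total step count: 16. Longest linear sequence: 9 steps (steps 1, 2, 3, 4, 5, 6, 14, 15, 16).

**Steps most likely to fail**

Step 14. With the vinyl reagent held near one equivalent, arylmagnesium species 19 and 21 may compete for the aryne and give oligomers. Residual vinylzinc may transfer to 16 faster than the hindered arylzinc does. Transmetalation of the doubly ortho-substituted arylzinc may be slow enough for protodemetalation, or for insertion of palladium into the aryl chloride of the expelled sulfonate, to intervene. The fallback sets out from 9 and 18 and comes back at 23. The aryne is generated and vinylmagnesiated as above but with a free excess of 18, and arylmagnesium 21 is quenched with I2 to give 4-iodo-2,2-dimethyl-5-vinyl-1,3-benzodioxole F1, which is purified so that no vinyl metal remains. Iodine–magnesium exchange of F1 with i-PrMgCl·LiCl gives 2,2-dimethyl-5-vinyl-1,3-benzodioxol-4-ylmagnesium chloride F2, ZnCl2 turns it into arylzinc 22, and a separate Negishi coupling with 16 under Pd(OAc)2 and SPhos gives 23.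

Step 15. The ruthenium carbene may load slowly onto the styrene, which has the bulky diarylacrylate in its ortho position, so that self-metathesis of 23 to the stilbene and catalyst decay compete. The fallback sets out from 23 (with 15 as second component) and comes back at 24. OsO4 (cat.) and NaIO4 with 2,6-lutidine in dioxane/H2O dihydroxylate the terminal vinyl group selectively to the 1,2-diol F3 (both epimers at the new carbinol carbon), which is cleaved in the same flask to the ring A aldehyde F4. Separately, 15 is acylated with diethylphosphonoacetic acid (DCC, DMAP) to the phosphonoacetate F5. Horner–Wadsworth–Emmons olefination of F4 with F5 (LiCl, DBU, MeCN) should give 24 with (E) geometry.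

Step 16. Hydrolysis of the four aryl ketals may stall before completion. The tert-butyl cation may alkylate catechol rings already set free. Strong protic acid may promote addition of the ring A C3 hydroxyl to the β-carbon of the diarylacrylate, closing the dihydrobenzofuran isomer. The free catechols may oxidise in air. The fallback sets out from 24 and comes back at 25 in two stages. Silica gel in refluxing toluene removes both tert-butyl esters as 2-methylpropene while all catechols are still masked, giving the tetra-acetonide diacid F6. BCl3 in CH2Cl2 at −78 °C, followed by aqueous quench, then opens the four acetonides without protic acid to give 25.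

**Further compounds**

F1 | step 14 | 4-iodo-2,2-dimethyl-5-vinyl-1,3-benzodioxole | C=Cc1ccc2OC(C)(C)Oc2c1I
F2 | step 14 | 2,2-dimethyl-5-vinyl-1,3-benzodioxol-4-ylmagnesium chloride | C=Cc1ccc2OC(C)(C)Oc2c1[Mg]Cl
F3 | step 15 | tert-butyl (R)-2-{[(E)-2-[5-(1,2-dihydroxyethyl)-2,2-dimethyl-1,3-benzodioxol-4-yl]-3-(2,2-dimethyl-1,3-benzodioxol-5-yl)acryloyl]oxy}-3-(2,2-dimethyl-1,3-benzodioxol-5-yl)propanoate (both epimers at the new carbinol carbon) | OCC(O)c1ccc2OC(C)(C)Oc2c1/C(=C\c1ccc2OC(C)(C)Oc2c1)C(=O)O[C@H](Cc1ccc2OC(C)(C)Oc2c1)C(=O)OC(C)(C)C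
F4 | step 15 | tert-butyl (R)-3-(2,2-dimethyl-1,3-benzodioxol-5-yl)-2-{[(E)-3-(2,2-dimethyl-1,3-benzodioxol-5-yl)-2-(5-formyl-2,2-dimethyl-1,3-benzodioxol-4-yl)acryloyl]oxy}propanoate | O=Cc1ccc2OC(C)(C)Oc2c1/C(=C\c1ccc2OC(C)(C)Oc2c1)C(=O)O[C@H](Cc1ccc2OC(C)(C)Oc2c1)C(=O)OC(C)(C)C
F5 | step 15 | tert-butyl (R)-2-{[2-(diethoxyphosphoryl)acetyl]oxy}-3-(2,2-dimethyl-1,3-benzodioxol-5-yl)propanoate | CCOP(=O)(OCC)CC(=O)O[C@H](Cc1ccc2OC(C)(C)Oc2c1)C(=O)OC(C)(C)C
F6 | step 16 | tetra-acetonide of salvianolic acid E with both carboxylic acids free | O=C(/C=C/c1ccc2OC(C)(C)Oc2c1/C(=C\c1ccc2OC(C)(C)Oc2c1)C(=O)O[C@H](Cc1ccc2OC(C)(C)Oc2c1)C(=O)O)O[C@H](Cc1ccc2OC(C)(C)Oc2c1)C(=O)O
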